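## Retrosynthetic overview
1. The target comes from aqueous acid treatment of a fully protected 3,4-diacyl-1,5-quinide, which opens the lactone and removes four MOM groups.
2. Two ester C–O disconnections (equatorial O-3 first, axial O-4 second) lead to a 1-O-MOM-quinide diol plus MOM-protected caffeic and p-coumaric acids.
3. Each cinnamic acid comes from a Mizoroki–Heck aryl–vinyl coupling of an aryl halide (from catechol or 4-iodophenol) with acrylic acid.
4. The diol comes from convex-face dihydroxylation of a bicyclic allylic lactone. That lactone comes from an enantioconvergent Pd-catalysed allylic C–H lactonisation of a racemic cyclohexene acid (new step, sets C1 and C5).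
5. Ring order: the carbocycle forms first (Diels–Alder of butadiene with 2-acetoxyacrylate from methyl pyruvate), the γ-lactone second (C–H activation), and the lactone is reopened last. The arene rings are bought.

Assumption: the SMILES is read as 3-O-(E)-caffeoyl-4-O-(E)-p-coumaroyl-(−)-quinic acid (IUPAC quinic acid numbering, used throughout). The sense of induction of the new step cannot be predicted, so the ligand enantiomer is not specified. The sense is checked by correlation of the dihydroxy lactone with natural (−)-quinide.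

## Route

Step 1
Reactants: 1 methyl pyruvate
Product: 2 methyl 2-acetoxyacrylate
Conditions: Ac2O (3 equiv), p-TsOH·H2O (3 mol %), 135 °C, AcOH distilled off
Reagents that add atoms: acetic anhydride, CC(=O)OC(C)=O
Why: Acid-catalysed enol acetylation of an α-keto ester, in which Ac2O traps the pyruvate enol and removal of AcOH drives the equilibrium; no stereocentre is formed.

Step 2
Reactants: 2 methyl 2-acetoxyacrylate; 3 buta-1,3-diene
Product: 4 rac-methyl 1-acetoxycyclohex-3-ene-1-carboxylate
Conditions: 3 (4 equiv), BHT (1 mol %), PhMe, sealed vessel, 160 °C, 36 h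
Reagents that add atoms: none
Why: Thermal Diels–Alder [4+2] of an ester-activated captodative dienophile with a symmetrical diene has no regiochemical issue, and C1 is formed racemic on purpose because step 5 erases and resets it.

Step 3
Reactants: 4 rac-methyl 1-acetoxycyclohex-3-ene-1-carboxylate
Product: 5 rac-1-hydroxycyclohex-3-ene-1-carboxylic acid
Conditions: LiOH·H2O (3.5 equiv), THF/MeOH/H2O, rt; then 1 M HCl to pH 2
Reagents that add atoms: lithium hydroxide, [Li+].[OH-]
Why: Saponification (BAc2) cleaves both the methyl ester and the acetate, while the isolated alkene and the tertiary carbinol are inert to base.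

Step 4
Reactants: 5 rac-1-hydroxycyclohex-3-ene-1-carboxylic acid
Product: 7 rac-1-(methoxymethoxy)cyclohex-3-ene-1-carboxylic acid, via rac-methoxymethyl 1-(methoxymethoxy)cyclohex-3-ene-1-carboxylate 6 (not isolated)
Conditions: MOMCl (3 equiv), iPr2NEt (4 equiv), (CH2Cl)2, 0→60 °C; then LiOH (1.5 equiv), THF/H2O, 0 °C; 1 M HCl to pH 3–4, 0 °C
Reagents that add atoms: chloromethyl methyl ether, COCCl; lithium hydroxide, [Li+].[OH-]
Why: MOM protection (O-alkylation) of OH and CO2H followed by selective saponification of the very labile MOM ester leaves the base-stable tertiary MOM ether, which blocks α-hydroxy-acid chelation or decarboxylation on Pd in step 5 and acylation at O-1 later.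

Step 5
Reactants: 7 rac-1-(methoxymethoxy)cyclohex-3-ene-1-carboxylic acid
Product: 8 (1S,5R)-1-(methoxymethoxy)-6-oxabicyclo[3.2.1]oct-3-en-7-one
Conditions: Pd(OCOCF3)2 (10 mol %), iPr-SPRIX (C2-symmetric spiro bis(isoxazoline), 12 mol %) of the handedness that delivers 8, p-benzoquinone (2 equiv), CH2Cl2, 30 °C, 48 h
Reagents that add atoms: none
Why: Proposed new method: enantioconvergent (stereoablative) allylic C–H lactonisation, in which electrophilic Pd(II) cleaves the less hindered, more electron-rich allylic C5–H (the C2–H bonds are neopentylic and deactivated by the O/CO2H-bearing C1) of either enantiomer of 7 to give the same catalyst-bound η3-cyclohexenyl species whose allyl unit C3–C4–C5 is bisected by a mirror plane through C1 and C4, so the racemic C1 centre is erased; the tethered carboxylate can reach only the two enantiotopic allyl termini on its own ring face (only the cis-bridged γ-lactone can form), the C2-symmetric ligand (one allyl complex, no rotamer problem) selects the terminus and so sets C1 and C5 together, and benzoquinone promotes C–O bond formation and reoxidises Pd(0) before it can re-ionise the product; the closest known reaction types are Pd(II)/benzoquinone allylic acyloxylation of cyclohexene through π-allyl-Pd, Pd(II)/SPRIX enantioselective oxidative allylic C–H esterification of acyclic 4-alkenoic acids to γ-lactones, and Pd(0) desymmetrisation of meso-cyclohexenyl π-allyl complexes by carboxylates, none of which has been used to converge a racemic ring acid onto one bridged lactone.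

Step 6
Reactants: 8 (1S,5R)-1-(methoxymethoxy)-6-oxabicyclo[3.2.1]oct-3-en-7-one
Product: 9 (1S,3R,4R,5R)-3,4-dihydroxy-1-(methoxymethoxy)-6-oxabicyclo[3.2.1]octan-7-one (1-O-MOM-(−)-quinide)
Conditions: OsO4 (2 mol %), NMO (1.5 equiv), acetone/H2O 5:1, rt
Reagents that add atoms: osmium tetroxide (catalytic O carrier), O=[Os](=O)(=O)=O; N-methylmorpholine N-oxide, C[N+]1([O-])CCOCC1; water, O
Why: Catalytic OsO4/NMO syn-dihydroxylation occurs on the open face of the carbocycle, anti to the axial O6–C7 lactone bridge, which sets C3 and C4 with both oxygens cis to O-1 and trans to O-5.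

Step 7
Reactants: 10 catechol
Product: 11 1,2-bis(methoxymethoxy)benzene
Conditions: MOMCl (2.6 equiv), iPr2NEt (3 equiv), CH2Cl2, 0 °C→rt
Reagents that add atoms: chloromethyl methyl ether, COCCl
Why: Standard MOM protection (phenoxide O-alkylation) masks both phenols against oxidation and later acylation.

Step 8
Reactants: 11 1,2-bis(methoxymethoxy)benzene
Product: 12 4-bromo-1,2-bis(methoxymethoxy)benzene
Conditions: NBS (1.05 equiv), MeCN, 0 °C→rt, dark
Reagents that add atoms: N-bromosuccinimide, O=C1CCC(=O)N1Br
Why: Electrophilic aromatic bromination of a 1,2-dialkoxyarene goes para to one oxygen (C4), because C3 is flanked by a MOM ether, and neutral NBS/MeCN leaves the acetals intact.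

Step 9
Reactants: 12 4-bromo-1,2-bis(methoxymethoxy)benzene; 13 acrylic acid
Product: 14 (E)-3-[3,4-bis(methoxymethoxy)phenyl]prop-2-enoic acid
Conditions: Pd(OAc)2 (2 mol %), P(o-tol)3 (6 mol %), Et3N (3 equiv), DMF, 100 °C
Reagents that add atoms: none
Why: Mizoroki–Heck coupling, in which syn-carbopalladation at the acrylate β-carbon and syn-β-hydride elimination give only the E-cinnamic acid, and MOM ethers are stable to the basic medium.

Step 10
Reactants: 15 4-iodophenol
Product: 16 1-iodo-4-(methoxymethoxy)benzene
Conditions: MOMCl (1.3 equiv), iPr2NEt (1.5 equiv), CH2Cl2, 0 °C→rt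
Reagents that add atoms: chloromethyl methyl ether, COCCl
Why: MOM protection (phenoxide O-alkylation) proceeds cleanly and the aryl iodide is untouched.

Step 11
Reactants: 16 1-iodo-4-(methoxymethoxy)benzene; 13 acrylic acid
Product: 17 (E)-3-[4-(methoxymethoxy)phenyl]prop-2-enoic acid
Conditions: Pd(OAc)2 (1 mol %), Et3N (3 equiv), MeCN, 80 °C
Reagents that add atoms: none
Why: Ligand-free Mizoroki–Heck coupling of an aryl iodide with acrylic acid is E-selective through syn-insertion and syn-β-H elimination.

Step 12
Reactants: 9 1-O-MOM-(−)-quinide; 14 (E)-3-[3,4-bis(methoxymethoxy)phenyl]prop-2-enoic acid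
Product: 18 1-O-methoxymethyl-3-O-[(E)-3,4-bis(methoxymethoxy)cinnamoyl]-1,5-quinide (4-OH free; O-1, O-3 and O-4 on one ring face, lactone bridge on the other)
Conditions: 14 (1.0 equiv), DCC (1.05 equiv), DMAP (10 mol %), CH2Cl2, −10→0 °C
Reagents that add atoms: none
Why: Steglich esterification is selective because in the rigid bicyclic chair the 3-OH is equatorial and open while the 4-OH is axial and flanked by the C5–O lactone bond, so one equivalent of acid at low temperature acylates O-3 and no stereocentre is touched.

Step 13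
Reactants: 18 1-O-methoxymethyl-3-O-[(E)-3,4-bis(methoxymethoxy)cinnamoyl]-1,5-quinide; 17 (E)-3-[4-(methoxymethoxy)phenyl]prop-2-enoic acid
Product: 19 1-O-methoxymethyl-3-O-[(E)-3,4-bis(methoxymethoxy)cinnamoyl]-4-O-[(E)-4-(methoxymethoxy)cinnamoyl]-1,5-quinide
Conditions: 17 (1.8 equiv), DCC (1.8 equiv), DMAP (50 mol %), CH2Cl2, rt→35 °C
Reagents that add atoms: none
Why: Steglich esterification with excess activated acid succeeds because O-1 is blocked and O-5 is tied up in the lactone, so the axial 4-OH is the only nucleophile, and afterwards no free OH is left for acyl migration.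

Step 14
Reactants: 19 1-O-methoxymethyl-3-O-[(E)-3,4-bis(methoxymethoxy)cinnamoyl]-4-O-[(E)-4-(methoxymethoxy)cinnamoyl]-1,5-quinide
Product: 20 (1R,3R,4S,5R)-3-{[(E)-3-(3,4-dihydroxyphenyl)prop-2-enoyl]oxy}-1,5-dihydroxy-4-{[(E)-3-(4-hydroxyphenyl)prop-2-enoyl]oxy}cyclohexane-1-carboxylic acid (target)
Conditions: 2 M aq HCl/THF 1:1, Ar, dark, 30 °C, 48–72 h; THF removed cold, reversed-phase C18
Reagents that add atoms: water, O
Why: In this acid-catalysed hydrolysis the four acetal-type MOM groups and the strained α-alkoxy γ-lactone cleave much faster than the conjugated cinnamate esters, acid suppresses O→O acyl migration, and only acyl–O or acetal C–O bonds break, so all four ring stereocentres and both E-alkenes are kept.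

## Compound list
1 | methyl pyruvate | COC(=O)C(C)=O | starting material
2 | methyl 2-acetoxyacrylate | C=C(OC(C)=O)C(=O)OC | intermediate
3 | buta-1,3-diene | C=CC=C | starting material
4 | rac-methyl 1-acetoxycyclohex-3-ene-1-carboxylate | COC(=O)C1(OC(C)=O)CC=CCC1 | intermediate
5 | rac-1-hydroxycyclohex-3-ene-1-carboxylic acid | OC(=O)C1(O)CC=CCC1 | intermediate
6 | rac-methoxymethyl 1-(methoxymethoxy)cyclohex-3-ene-1-carboxylate | COCOC(=O)C1(OCOC)CC=CCC1 | intermediate (not isolated)
7 | rac-1-(methoxymethoxy)cyclohex-3-ene-1-carboxylic acid | COCOC1(C(=O)O)CC=CCC1 | intermediate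
8 | (1S,5R)-1-(methoxymethoxy)-6-oxabicyclo[3.2.1]oct-3-en-7-one | O=C1O[C@H]2C=CC[C@]1(OCOC)C2 | intermediate
9 | (1S,3R,4R,5R)-3,4-dihydroxy-1-(methoxymethoxy)-6-oxabicyclo[3.2.1]octan-7-one | O=C1O[C@H]2[C@H](O)[C@H](O)C[C@]1(OCOC)C2 | intermediate
10 | catechol | Oc1ccccc1O | starting material
11 | 1,2-bis(methoxymethoxy)benzene | COCOc1ccccc1OCOC | intermediate
12 | 4-bromo-1,2-bis(methoxymethoxy)benzene | COCOc1ccc(Br)cc1OCOC | intermediate
13 | acrylic acid | C=CC(=O)O | starting material
14 | (E)-3-[3,4-bis(methoxymethoxy)phenyl]prop-2-enoic acid | COCOc1ccc(/C=C/C(=O)O)cc1OCOC | intermediate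
15 | 4-iodophenol | Oc1ccc(I)cc1 | starting material
16 | 1-iodo-4-(methoxymethoxy)benzene | COCOc1ccc(I)cc1 | intermediate
17 | (E)-3-[4-(methoxymethoxy)phenyl]prop-2-enoic acid | COCOc1ccc(/C=C/C(=O)O)cc1 | intermediate
18 | 1-O-methoxymethyl-3-O-[(E)-3,4-bis(methoxymethoxy)cinnamoyl]-1,5-quinide | O=C1O[C@H]2[C@H](O)[C@H](OC(=O)/C=C/c3ccc(OCOC)c(OCOC)c3)C[C@]1(OCOC)C2 | intermediate
19 | 1-O-methoxymethyl-3-O-[(E)-3,4-bis(methoxymethoxy)cinnamoyl]-4-O-[(E)-4-(methoxymethoxy)cinnamoyl]-1,5-quinide | O=C1O[C@H]2[C@H](OC(=O)/C=C/c3ccc(OCOC)cc3)[C@H](OC(=O)/C=C/c3ccc(OCOC)c(OCOC)c3)C[C@]1(OCOC)C2 | intermediate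
20 | 3-O-(E)-caffeoyl-4-O-(E)-p-coumaroyl-(−)-quinic acid | O=C(/C=C/c1ccc(O)cc1)O[C@H]1[C@H](O)C[C@](O)(C(=O)O)C[C@H]1OC(=O)/C=C/c1ccc(O)c(O)c1 | target

## Step count
- Total step count: 14.
- Longest linear sequence: 9 (steps 1–6, 12, 13, 14).

## Steps most likely to fail

**Risk A, step 5 (the new reaction).**
- A competing anti-oxypalladation/β-hydride elimination pathway would keep the memory of C1 and give racemic 8.
- C2–H cleavage would lead to other lactones or allylic esters.
- Pd(0) re-ionisation of the allylic lactone would erode the ee.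

The fallback uses known chemistry only. It sets out from 7 and comes back at 8. rac-7 is resolved by fractional crystallisation with 1-phenylethylamine (a single enantiomer, chosen so that the salt of the (S)-acid separates) from acetone to give 1-phenylethylammonium (S)-1-(methoxymethoxy)cyclohex-3-ene-1-carboxylate F1. Cold dilute acid liberates (S)-1-(methoxymethoxy)cyclohex-3-ene-1-carboxylic acid F2. Iodolactonisation (I2, KI, NaHCO3, CH2Cl2/H2O, 0 °C) proceeds by anti addition, with the carboxylate on the γ-carbon and the iodide axial, and gives (1S,4R,5R)-4-iodo-1-(methoxymethoxy)-6-oxabicyclo[3.2.1]octan-7-one F3. DBU (PhMe, 80 °C) then effects anti-E2 loss of HI away from the lactone oxygen to give 8.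

**Risk B, step 12.** The O-3/O-4 selectivity may be incomplete, or DMAP may promote 3→4 migration in the cis-diol monoester.

The fallback reverses the order of acylation with a temporary silyl group. It sets out from 9 and comes back at 19, bypassing 18. Selective equatorial silylation (TBSCl 1.1 equiv, imidazole, DMF, 0 °C) gives 1-O-methoxymethyl-3-O-(tert-butyldimethylsilyl)-1,5-quinide F4. DCC/DMAP with 17 gives 1-O-methoxymethyl-3-O-(tert-butyldimethylsilyl)-4-O-[(E)-4-(methoxymethoxy)cinnamoyl]-1,5-quinide F5. HF·pyridine (THF, 0 °C, acidic so no migration) gives 1-O-methoxymethyl-4-O-[(E)-4-(methoxymethoxy)cinnamoyl]-1,5-quinide F6. DCC/DMAP with 14 on the now free equatorial 3-OH gives 19.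

**Risk C, step 14.** The lactone may open incompletely in the THF-rich medium needed to dissolve 19, or 4→5 acyl migration may occur during the long reaction time.

The fallback decouples the two events and changes the order of bond cleavage. It sets out from 19 and comes back at 20. TFA/CH2Cl2 with a few equivalents of water (0 °C) has low water activity, so the lactone stays closed while all four MOM groups are removed. This gives the isolable 3-O-(E)-caffeoyl-4-O-(E)-p-coumaroyl-1,5-quinide F7. This water-compatible compound alone is then hydrolysed on a sulfonic acid ion-exchange resin (H+ form) in H2O/MeCN 9:1 at rt, where the lactone/acid equilibrium lies on the acid side. Filtration and lyophilisation then give 20.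

## Further compounds
F1 | step 5 | 1-phenylethylammonium (S)-1-(methoxymethoxy)cyclohex-3-ene-1-carboxylate (amine stereochemistry not shown) | COCO[C@]1(C(=O)[O-])CC=CCC1.CC([NH3+])c1ccccc1
F2 | step 5 | (S)-1-(methoxymethoxy)cyclohex-3-ene-1-carboxylic acid | COCO[C@]1(C(=O)O)CC=CCC1
F3 | step 5 | (1S,4R,5R)-4-iodo-1-(methoxymethoxy)-6-oxabicyclo[3.2.1]octan-7-one | O=C1O[C@H]2[C@H](I)CC[C@]1(OCOC)C2
F4 | step 12 | 1-O-methoxymethyl-3-O-(tert-butyldimethylsilyl)-1,5-quinide | O=C1O[C@H]2[C@H](O)[C@H](O[Si](C)(C)C(C)(C)C)C[C@]1(OCOC)C2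
F5 | step 12 | 1-O-methoxymethyl-3-O-(tert-butyldimethylsilyl)-4-O-[(E)-4-(methoxymethoxy)cinnamoyl]-1,5-quinide | O=C1O[C@H]2[C@H](OC(=O)/C=C/c3ccc(OCOC)cc3)[C@H](O[Si](C)(C)C(C)(C)C)C[C@]1(OCOC)C2
F6 | step 12 | 1-O-methoxymethyl-4-O-[(E)-4-(methoxymethoxy)cinnamoyl]-1,5-quinide | O=C1O[C@H]2[C@H](OC(=O)/C=C/c3ccc(OCOC)cc3)[C@H](O)C[C@]1(OCOC)C2
F7 | step 14 | 3-O-(E)-caffeoyl-4-O-(E)-p-coumaroyl-1,5-quinide | O=C1O[C@H]2[C@H](OC(=O)/C=C/c3ccc(O)cc3)[C@H](OC(=O)/C=C/c3ccc(O)c(O)c3)C[C@]1(O)C2
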